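**Retrosynthetic overview**
- Feature: in the dihydrofuran (ring A), C3a and O1 (the oxygen on C7a) of the benzo ring B are 1,3-related. This is the relationship between carbene carbon and carbonyl oxygen in an ortho-quinone diazide. C2 carries ring C, whose para oxygen can stabilise a positive charge at C2.
- Late disconnections: six benzyl groups; the C3 methyl ester back to a CH2OTBS group; the C4 (E)-acrylate back to a C4 aldehyde plus the malonic half-ester of tribenzyl (R)-danshensu (ring D).
- Key disconnection: C3–C3a and O1–C2 are cut together. This gives a formyl-bearing ortho-quinone diazide (ring B) and an (E)-cinnamyl silyl ether (ring C), joined by a chiral dirhodium carboxylate in a formal [3+2] cycloaddition.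
- Ring order: rings B, C and D are bought. Ring A is the only ring made, in step 7, together with C2 and C3. The third stereocentre comes with (R)-danshensu.

Key step: step 7

Assumption: the enantiomer of Rh2(PTTL)4 (dirhodium tetrakis[N-phthaloyl-tert-leucinate]) that induces the (2S,3R) sense in step 7 is identified in a first run, and the route is written for it.

Step 1
Reactants: 1 4-(benzyloxy)-3-hydroxybenzaldehyde
Product: 2 4-(benzyloxy)-3-hydroxy-2-nitrobenzaldehyde
Conditions: 65% HNO3 (1.1 equiv), AcOH, 10 °C; silica chromatography to remove the 6-nitro isomer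
Reagents that add atoms: nitric acid, O[N+](=O)[O-]
Why: Electrophilic aromatic nitration in which the free 3-OH is the dominant director and activates C2 (ortho) and C6 (para), the pattern known for isovanillin-type phenols; the wanted 2-nitro compound is an internally hydrogen-bonded ortho-nitrophenol and should run well ahead of the more polar 6-nitro isomer on silica, while the unactivated benzyl ring and the aldehyde are left alone at this temperature.

Step 2
Reactants: 2 4-(benzyloxy)-3-hydroxy-2-nitrobenzaldehyde
Product: 3 2-amino-4-(benzyloxy)-3-hydroxybenzaldehyde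
Conditions: Fe powder, NH4Cl, EtOH–H2O, 70 °C, argon; filter, extract, use the same day
Reagents that add atoms: none
Why: Béchamp-type iron reduction under nearly neutral conditions takes the nitro group to the amine without touching the aldehyde or the benzyl ether, and because 3 is both an ortho-aminobenzaldehyde and an ortho-aminophenol it is carried on without storage.

Step 3
Reactants: 3 2-amino-4-(benzyloxy)-3-hydroxybenzaldehyde
Product: 5 2-(benzyloxy)-6-diazo-5-formylcyclohexa-2,4-dien-1-one, via diazonium chloride 4 (not isolated)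
Conditions: NaNO2, 2 M HCl, THF–H2O, 0 °C; then NaHCO3 to pH 7, CH2Cl2 extraction, dark, kept cold (energetic, light-sensitive compound, small batches)
Reagents that add atoms: sodium nitrite, [Na+].[O-]N=O
Why: Diazotisation of an ortho-aminophenol, in which nitrous acid gives diazonium salt 4 whose phenol is strongly acidified by the ortho diazonium group, so that mild base removes HCl and leaves the neutral, extractable ortho-quinone diazide with the diazo carbon lying between the carbonyl carbon and the formyl-bearing carbon.

Step 4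
Reactants: 6 caffeic acid
Product: 7 benzyl (E)-3-[3,4-bis(benzyloxy)phenyl]prop-2-enoate
Conditions: BnBr (3.3 equiv), K2CO3, DMF, 60 °C, argon
Reagents that add atoms: benzyl bromide, BrCc1ccccc1
Why: Williamson etherification of both phenols and SN2 alkylation of the carboxylate take place in one operation and leave the E-alkene unchanged.

Step 5
Reactants: 7 benzyl (E)-3-[3,4-bis(benzyloxy)phenyl]prop-2-enoate
Product: 8 (E)-3-[3,4-bis(benzyloxy)phenyl]prop-2-en-1-ol
Conditions: i-Bu2AlH (2.5 equiv), CH2Cl2, −78 → 0 °C; aq. KNaC4H4O6 (potassium sodium tartrate) work-up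
Reagents that add atoms: none
Why: 1,2-Reduction of an α,β-unsaturated ester by i-Bu2AlH at low temperature gives the allylic alcohol with the E-alkene and the aryl benzyl ethers intact.

Step 6
Reactants: 8 (E)-3-[3,4-bis(benzyloxy)phenyl]prop-2-en-1-ol
Product: 9 (E)-3-[3,4-bis(benzyloxy)phenyl]allyl tert-butyldimethylsilyl ether
Conditions: TBSCl, imidazole, CH2Cl2, 23 °C
Reagents that add atoms: tert-butyldimethylsilyl chloride, CC(C)(C)[Si](C)(C)Cl
Why: Imidazole-promoted silylation masks the hydroxyl, which would otherwise undergo O–H insertion with the carbene, and the bulky silyl group makes the ether oxygen a poor ylide-forming nucleophile while the alkene stays electron-rich.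

Step 7
Reactants: 5 2-(benzyloxy)-6-diazo-5-formylcyclohexa-2,4-dien-1-one; 9 (E)-3-[3,4-bis(benzyloxy)phenyl]allyl tert-butyldimethylsilyl ether
Product: 12 (2S,3R)-7-(benzyloxy)-2-[3,4-bis(benzyloxy)phenyl]-3-{[(tert-butyldimethylsilyl)oxy]methyl}-2,3-dihydro-1-benzofuran-4-carbaldehyde, via rhodium carbene 10 (not isolated), via benzylic zwitterion 11 (not isolated)
Conditions: Rh2(PTTL)4 (2 mol %, enantiomer chosen for the configuration of 12), 9 (3 equiv, excess recovered), PhCF3, 4 Å molecular sieves, 25–40 °C, dark, 5 added by syringe pump over 6 h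
Reagents that add atoms: none
Why: Proposed new method: the catalyst expels N2 from 5 to give the electrophilic quinoid carbene 10, whose carbene carbon is the future C3a and whose neighbouring carbonyl oxygen is the future O1, and the alkene of 9 attacks it through the CH2OTBS-bearing carbon (bond C3–C3a) so that the charge builds at C2 and is spread by the 4-benzyloxy group of ring C into a para-quinone-methide oxonium ion. As rhodium departs, ring B regains aromaticity (zwitterion 11) and its phenoxide oxygen adds to C2 in a 5-exo-trig closure (bond O1–C2), which makes ring A, the only ring formed. The closest known reaction type is the Rh2(OAc)4-catalysed formal [3+2] cycloaddition of cyclic 2-diazo-1,3-dicarbonyl compounds and ortho-quinone diazides with styrenes and enol ethers; new here are a 1,2-disubstituted styrene, a monocyclic diazide flanked by a formyl group, and the demand for high enantiocontrol from a chiral carboxylate. C3 is fixed in the C–C bond-forming event, where the phthalimido walls of the catalyst leave one approach to the carbene open and so select the alkene face, whereas C2 is fixed afterwards by the substrate, because the freely rotating cation closes with ring C anti to the CH2OTBS group, giving the trans and also more stable isomer. Regioselectivity rests on the benzylic, para-oxygen-stabilised cation at C2; chemoselectivity over formyl oxygen, silyl ether oxygen, allylic C–H bonds and arene rings rests on the high nucleophilicity of the 3,4-dialkoxystyrene, the bulk of the TBS group, the fact that the formyl oxygen of 10 could reach the carbene only through a four-membered ring, and the slow addition of 5 to an excess of 9.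

Step 8
Reactants: 13 (R)-3-(3,4-dihydroxyphenyl)lactic acid (danshensu)
Product: 14 benzyl (R)-3-[3,4-bis(benzyloxy)phenyl]-2-hydroxypropanoate
Conditions: BnBr (3.3 equiv), K2CO3, DMF, 23 °C, argon
Reagents that add atoms: benzyl bromide, BrCc1ccccc1
Why: Williamson etherification and carboxylate alkylation as in step 4; K2CO3 is too weak to alkylate the secondary alcohol or to enolise the α-hydroxy ester at room temperature, so the R centre bought with 13 is kept.

Step 9
Reactants: 14 benzyl (R)-3-[3,4-bis(benzyloxy)phenyl]-2-hydroxypropanoate; 15 Meldrum's acid (2,2-dimethyl-1,3-dioxane-4,6-dione)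
Product: 16 3-{[(2R)-1-(benzyloxy)-3-[3,4-bis(benzyloxy)phenyl]-1-oxopropan-2-yl]oxy}-3-oxopropanoic acid
Conditions: toluene, 110 °C
Reagents that add atoms: none
Why: Thermal alcoholysis of Meldrum's acid, in which the alcohol attacks a ring carbonyl and acetone is lost, gives the malonic half-ester directly, and the C–O bond at the stereocentre is not broken, so the configuration is retained.

Step 10
Reactants: 12 (2S,3R)-7-(benzyloxy)-2-[3,4-bis(benzyloxy)phenyl]-3-{[(tert-butyldimethylsilyl)oxy]methyl}-2,3-dihydro-1-benzofuran-4-carbaldehyde; 16 3-{[(2R)-1-(benzyloxy)-3-[3,4-bis(benzyloxy)phenyl]-1-oxopropan-2-yl]oxy}-3-oxopropanoic acid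
Product: 18 benzyl (2R)-3-[3,4-bis(benzyloxy)phenyl]-2-({(2E)-3-[(2S,3R)-7-(benzyloxy)-2-[3,4-bis(benzyloxy)phenyl]-3-{[(tert-butyldimethylsilyl)oxy]methyl}-2,3-dihydro-1-benzofuran-4-yl]prop-2-enoyl}oxy)propanoate, via alkylidene malonate half-ester 17 (not isolated)
Conditions: 16 (1.5 equiv), pyridine, piperidine (0.3 equiv), 65 °C
Reagents that add atoms: none
Why: Knoevenagel condensation in the Doebner variant with a malonic half-ester, in which piperidine activates the aldehyde, condensation gives 17 and pyridine-promoted decarboxylation delivers the thermodynamically preferred E-cinnamate; it is placed before oxidation of the C3 side chain so that no acidic C3–H meets the base, and before desilylation so that a free C3 CH2OH cannot form a lactol with the C4 aldehyde.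

Step 11
Reactants: 18 silyl ether cinnamate (name as in step 10)
Product: 19 benzyl (2R)-3-[3,4-bis(benzyloxy)phenyl]-2-({(2E)-3-[(2S,3R)-7-(benzyloxy)-2-[3,4-bis(benzyloxy)phenyl]-3-(hydroxymethyl)-2,3-dihydro-1-benzofuran-4-yl]prop-2-enoyl}oxy)propanoate
Conditions: HF·pyridine, pyridine–THF, 0 → 23 °C
Reagents that add atoms: none
Why: Fluoride cleavage of a primary TBS ether under weakly acidic, non-nucleophilic conditions spares both esters, the benzyl ethers and all three stereocentres, which basic fluoride sources might endanger.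

Step 12
Reactants: 19 primary alcohol (name as in step 11)
Product: 20 benzyl (2R)-3-[3,4-bis(benzyloxy)phenyl]-2-({(2E)-3-[(2S,3S)-7-(benzyloxy)-2-[3,4-bis(benzyloxy)phenyl]-3-formyl-2,3-dihydro-1-benzofuran-4-yl]prop-2-enoyl}oxy)propanoate
Conditions: Dess–Martin periodinane, CH2Cl2, 0 → 23 °C; short silica plug, used at once
Reagents that add atoms: none
Why: Dess–Martin oxidation stops at the aldehyde and works without base, so neither enolisation at C3 nor β-elimination of the O1 phenoxide is triggered (the descriptor at C3 changes to S through priorities only).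

Step 13
Reactants: 20 C3 aldehyde (name as in step 12)
Product: 21 (2S,3S)-7-(benzyloxy)-4-[(1E)-3-{[(2R)-1-(benzyloxy)-3-[3,4-bis(benzyloxy)phenyl]-1-oxopropan-2-yl]oxy}-3-oxoprop-1-en-1-yl]-2-[3,4-bis(benzyloxy)phenyl]-2,3-dihydro-1-benzofuran-3-carboxylic acid
Conditions: NaClO2, NaH2PO4, 2-methyl-2-butene (excess), t-BuOH–THF–H2O, 0 → 23 °C
Reagents that add atoms: sodium chlorite, [Na+].[O-]Cl=O
Why: Pinnick oxidation at about pH 4 converts the aldehyde into the acid without epimerising conditions, and the alkene scavenger removes hypochlorous acid before it can chlorinate the electron-rich rings.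

Step 14
Reactants: 21 C3 carboxylic acid (name as in step 13)
Product: 22 methyl (2S,3S)-7-(benzyloxy)-4-[(1E)-3-{[(2R)-1-(benzyloxy)-3-[3,4-bis(benzyloxy)phenyl]-1-oxopropan-2-yl]oxy}-3-oxoprop-1-en-1-yl]-2-[3,4-bis(benzyloxy)phenyl]-2,3-dihydro-1-benzofuran-3-carboxylate
Conditions: TMSCHN2 (1.2 equiv), toluene–MeOH 4:1, 0 °C; AcOH quench
Reagents that add atoms: (trimethylsilyl)diazomethane, C[Si](C)(C)C=[N+]=[N-]
Why: Diazoalkane esterification methylates the only free acid without any base, which avoids the retro-oxa-Michael opening of ring A that carbonate and alkyl halide conditions could provoke, and no free phenol is present to compete.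

Step 15
Reactants: 22 hexabenzyl methyl ester (name as in step 14)
Product: 23 monomethyl lithospermate, (2R)-3-(3,4-dihydroxyphenyl)-2-({(2E)-3-[(2S,3S)-2-(3,4-dihydroxyphenyl)-7-hydroxy-3-(methoxycarbonyl)-2,3-dihydro-1-benzofuran-4-yl]prop-2-enoyl}oxy)propanoic acid
Conditions: BCl3 (12 equiv), pentamethylbenzene (18 equiv), CH2Cl2, −78 → −20 °C; H2O–THF quench, EtOAc extraction, reversed-phase chromatography
Reagents that add atoms: none
Why: Lewis-acid debenzylation with Friedel–Crafts capture of each benzyl cation by the non-basic scavenger is known for aryl benzyl ethers and benzyl esters, needs no hydrogen and so spares the cinnamate C=C, leaves the methyl ester and the secondary acyloxy group because neither can give a stabilised cation, and any transient ionisation of C2–O1 should reclose anti to the untouched C3 substituent to restore the same trans isomer.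

**Compound list**
1 | 4-(benzyloxy)-3-hydroxybenzaldehyde | O=Cc1ccc(OCc2ccccc2)c(O)c1 | starting material
2 | 4-(benzyloxy)-3-hydroxy-2-nitrobenzaldehyde | O=Cc1ccc(OCc2ccccc2)c(O)c1[N+](=O)[O-] | intermediate
3 | 2-amino-4-(benzyloxy)-3-hydroxybenzaldehyde | O=Cc1ccc(OCc2ccccc2)c(O)c1N | intermediate
4 | 3-(benzyloxy)-6-formyl-2-hydroxybenzenediazonium chloride | O=Cc1ccc(OCc2ccccc2)c(O)c1[N+]#N.[Cl-] | intermediate
5 | 2-(benzyloxy)-6-diazo-5-formylcyclohexa-2,4-dien-1-one | O=CC1=CC=C(OCc2ccccc2)C(=O)C1=[N+]=[N-] | intermediate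
6 | caffeic acid | O=C(O)/C=C/c1ccc(O)c(O)c1 | starting material
7 | benzyl (E)-3-[3,4-bis(benzyloxy)phenyl]prop-2-enoate | O=C(OCc1ccccc1)/C=C/c1ccc(OCc2ccccc2)c(OCc2ccccc2)c1 | intermediate
8 | (E)-3-[3,4-bis(benzyloxy)phenyl]prop-2-en-1-ol | OC/C=C/c1ccc(OCc2ccccc2)c(OCc2ccccc2)c1 | intermediate
9 | (E)-3-[3,4-bis(benzyloxy)phenyl]allyl tert-butyldimethylsilyl ether | CC(C)(C)[Si](C)(C)OC/C=C/c1ccc(OCc2ccccc2)c(OCc2ccccc2)c1 | intermediate
10 | dirhodium carbene from 5 and Rh2(PTTL)4, carbene carbon = future C3a (written with ionic carboxylates, PTTL stereochemistry not shown) | O=CC1=CC=C(OCc2ccccc2)C(=O)C1=[Rh+2].[Rh+2].CC(C)(C)C(N1C(=O)c2ccccc2C1=O)C(=O)[O-].CC(C)(C)C(N1C(=O)c2ccccc2C1=O)C(=O)[O-].CC(C)(C)C(N1C(=O)c2ccccc2C1=O)C(=O)[O-].CC(C)(C)C(N1C(=O)c2ccccc2C1=O)C(=O)[O-] | intermediate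
11 | zwitterion with the C3–C3a bond made: ring B phenoxide, (R)-configured future C3, C2 cation drawn as para-quinone-methide oxonium ion of ring C | CC(C)(C)[Si](C)(C)OC[C@H](C=C1C=CC(=[O+]Cc2ccccc2)C(OCc2ccccc2)=C1)c1c(C=O)ccc(OCc2ccccc2)c1[O-] | intermediate
12 | (2S,3R)-7-(benzyloxy)-2-[3,4-bis(benzyloxy)phenyl]-3-{[(tert-butyldimethylsilyl)oxy]methyl}-2,3-dihydro-1-benzofuran-4-carbaldehyde (trans) | CC(C)(C)[Si](C)(C)OC[C@H]1c2c(C=O)ccc(OCc3ccccc3)c2O[C@@H]1c1ccc(OCc2ccccc2)c(OCc2ccccc2)c1 | intermediate
13 | (R)-3-(3,4-dihydroxyphenyl)lactic acid (danshensu) | O[C@H](Cc1ccc(O)c(O)c1)C(=O)O | starting material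
14 | benzyl (R)-3-[3,4-bis(benzyloxy)phenyl]-2-hydroxypropanoate | O[C@H](Cc1ccc(OCc2ccccc2)c(OCc2ccccc2)c1)C(=O)OCc1ccccc1 | intermediate
15 | Meldrum's acid | CC1(C)OC(=O)CC(=O)O1 | starting material
16 | 3-{[(2R)-1-(benzyloxy)-3-[3,4-bis(benzyloxy)phenyl]-1-oxopropan-2-yl]oxy}-3-oxopropanoic acid | OC(=O)CC(=O)O[C@H](Cc1ccc(OCc2ccccc2)c(OCc2ccccc2)c1)C(=O)OCc1ccccc1 | intermediate
17 | alkylidene malonate half-ester: 18 with an additional CO2H on the acrylate α-carbon, (2S,3R) core, (R) side chain, C=C geometry undefined | CC(C)(C)[Si](C)(C)OC[C@H]1c2c(C=C(C(=O)O)C(=O)O[C@H](Cc3ccc(OCc4ccccc4)c(OCc4ccccc4)c3)C(=O)OCc3ccccc3)ccc(OCc3ccccc3)c2O[C@@H]1c1ccc(OCc2ccccc2)c(OCc2ccccc2)c1 | intermediate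
18 | (E)-cinnamate with C3 CH2OTBS, (2S,3R) core, (R) side chain (full name in step 10) | CC(C)(C)[Si](C)(C)OC[C@H]1c2c(/C=C/C(=O)O[C@H](Cc3ccc(OCc4ccccc4)c(OCc4ccccc4)c3)C(=O)OCc3ccccc3)ccc(OCc3ccccc3)c2O[C@@H]1c1ccc(OCc2ccccc2)c(OCc2ccccc2)c1 | intermediate
19 | C3 hydroxymethyl cinnamate, (2S,3R), (R) (full name in step 11) | OC[C@H]1c2c(/C=C/C(=O)O[C@H](Cc3ccc(OCc4ccccc4)c(OCc4ccccc4)c3)C(=O)OCc3ccccc3)ccc(OCc3ccccc3)c2O[C@@H]1c1ccc(OCc2ccccc2)c(OCc2ccccc2)c1 | intermediate
20 | C3 formyl cinnamate, (2S,3S), (R) (full name in step 12) | O=C[C@H]1c2c(/C=C/C(=O)O[C@H](Cc3ccc(OCc4ccccc4)c(OCc4ccccc4)c3)C(=O)OCc3ccccc3)ccc(OCc3ccccc3)c2O[C@@H]1c1ccc(OCc2ccccc2)c(OCc2ccccc2)c1 | intermediate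
21 | C3 carboxylic acid, (2S,3S), (R) (full name in step 13) | OC(=O)[C@H]1c2c(/C=C/C(=O)O[C@H](Cc3ccc(OCc4ccccc4)c(OCc4ccccc4)c3)C(=O)OCc3ccccc3)ccc(OCc3ccccc3)c2O[C@@H]1c1ccc(OCc2ccccc2)c(OCc2ccccc2)c1 | intermediate
22 | hexabenzyl monomethyl lithospermate, (2S,3S), (R) (full name in step 14) | COC(=O)[C@H]1c2c(/C=C/C(=O)O[C@H](Cc3ccc(OCc4ccccc4)c(OCc4ccccc4)c3)C(=O)OCc3ccccc3)ccc(OCc3ccccc3)c2O[C@@H]1c1ccc(OCc2ccccc2)c(OCc2ccccc2)c1 | intermediate
23 | monomethyl lithospermate, (2S,3S), (R), E | COC(=O)[C@H]1c2c(/C=C/C(=O)O[C@H](Cc3ccc(O)c(O)c3)C(=O)O)ccc(O)c2O[C@@H]1c1ccc(O)c(O)c1 | target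

**Step count**
- Total steps: 15.
- Longest linear sequence: 10 (steps 1–3, 7, 10–15). The line from 6 through steps 4–6 is equally long.

**Steps most likely to fail**

1. Step 7.
 - Risk: the chiral pocket may discriminate weakly between the two alkene faces. Capture of the hindered carbene by a 1,2-disubstituted alkene may also be slow. In that case carbonyl-ylide formation at formyl oxygen, attack on the electron-rich arenes or Wolff-type ring contraction could take over.
 - Fallback (known chemistry): absolute control is moved from the catalyst to the resident danshensu stereocentre. Setting out from 5 and 9, the cycloaddition is run with the small achiral catalyst Rh2(OAc)4, the documented form of this reaction type. It should give the trans product as a racemate, that is 12 together with its mirror image, the (2R,3S)-aldehyde F1.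
 - The mixture is condensed with enantiopure 16 under the conditions of step 10. This turns the enantiomers into diastereomers, 18 and the (2R,3S)-core cinnamate F2. These are separated by chromatography or crystallisation, and the route is rejoined at 18.

2. Step 15.
 - Risk: the benzyl ester may cleave slowly compared with the aryl ethers, forcing higher temperatures. At those temperatures the C2–O1 bond could ionise and the cation be captured by the scavenger. Boron chelates of the catechols could also complicate release of the product.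
 - Fallback: acidolysis is replaced by a neutral reductive silylation followed by desilylation. Setting out from 22, Pd(OAc)2 (catalytic), Et3SiH and Et3N in CH2Cl2 at 23 °C effect a silane hydrogenolysis. This method is known to turn benzyl ethers and esters into triethylsilyl derivatives in aprotic medium without saturating C=C bonds.
 - It should give the hexakis(triethylsilyl) derivative F3. Brief treatment with HF·pyridine in THF at 0 °C removes all silyl groups, and the route is rejoined at 23.

3. Step 2.
 - Risk: the ortho-aminobenzaldehyde may self-condense and the aminophenol may oxidise in air during reduction and work-up, before diazotisation can be done.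
 - Fallback: the aldehyde is masked while the amine is generated. Setting out from 2, HC(OMe)3 and catalytic p-TsOH in MeOH give the nitro acetal 6-(benzyloxy)-3-(dimethoxymethyl)-2-nitrophenol F4. Hydrogenation over sulfided Pt/C in EtOAc, which spares aryl benzyl ethers, gives the amino acetal 2-amino-6-(benzyloxy)-3-(dimethoxymethyl)phenol F5.
 - F5 is dissolved directly in 2 M HCl–THF at 0 °C. The acetal is lost there only while the nitrogen is protonated. NaNO2 is added at once and neutralisation with NaHCO3 follows as in step 3, so that the route is rejoined at 5.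

**Further compounds**
F1 | step 7 | (2R,3S)-7-(benzyloxy)-2-[3,4-bis(benzyloxy)phenyl]-3-{[(tert-butyldimethylsilyl)oxy]methyl}-2,3-dihydro-1-benzofuran-4-carbaldehyde (mirror image of 12) | CC(C)(C)[Si](C)(C)OC[C@@H]1c2c(C=O)ccc(OCc3ccccc3)c2O[C@H]1c1ccc(OCc2ccccc2)c(OCc2ccccc2)c1
F2 | step 7 | diastereomer of 18 with (2R,3S) core and (R) side chain | CC(C)(C)[Si](C)(C)OC[C@@H]1c2c(/C=C/C(=O)O[C@H](Cc3ccc(OCc4ccccc4)c(OCc4ccccc4)c3)C(=O)OCc3ccccc3)ccc(OCc3ccccc3)c2O[C@H]1c1ccc(OCc2ccccc2)c(OCc2ccccc2)c1
F3 | step 15 | hexakis(triethylsilyl) monomethyl lithospermate (five aryl silyl ethers, one silyl ester), (2S,3S), (R) | COC(=O)[C@H]1c2c(/C=C/C(=O)O[C@H](Cc3ccc(O[Si](CC)(CC)CC)c(O[Si](CC)(CC)CC)c3)C(=O)O[Si](CC)(CC)CC)ccc(O[Si](CC)(CC)CC)c2O[C@@H]1c1ccc(O[Si](CC)(CC)CC)c(O[Si](CC)(CC)CC)c1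
F4 | step 2 | 6-(benzyloxy)-3-(dimethoxymethyl)-2-nitrophenol | COC(OC)c1ccc(OCc2ccccc2)c(O)c1[N+](=O)[O-]
F5 | step 2 | 2-amino-6-(benzyloxy)-3-(dimethoxymethyl)phenol | COC(OC)c1ccc(OCc2ccccc2)c(O)c1N
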